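**Strategy.** The flavone is disconnected at O1''–C8a'', C4a''–C4'' and O1''–C2''. On its benzo ring (ring A'') the pyranone oxygen on C8a'' and the C4'' carbonyl on C4a'' sit on neighbouring carbons, between the C5'' ether and the C8''–C8 biaryl bond. An aryne C4a''≡C8a'' can therefore take up both from one arylpropiolic acid: C–O insertion and oxa-Michael closure build the whole pyranone ring in a single operation. The precursor is a 2-aryl-3,5-bis(benzyloxy)-6-(trimethylsilyl)phenyl triflate whose aryl group is a MOM-protected phloroacetophenone ring. Its acetyl group later becomes a chromone, and rhodium-catalysed asymmetric arylation sets C2 as S.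

Key step: step 9

Assumption: the target SMILES fixes only C2; the sense of the hindered C8–C8'' axis is not defined, so it is not controlled and either atropisomer about that bond counts as the target.

Assumption: the (S)-ligand in step 11 is taken to deliver the aryl group to the Re face of C2; if a trial on 5,7-bis(benzyloxy)chromone shows the opposite sense, the (R)-ligand is used instead.

Design remark: the aryl ring of the aryne precursor already carries the acetyl carbon of the flavanone and three differentiated oxygens (MOM on the future O1, benzyl on the others). No statistical mono-protection and no acid-mediated ring closure is therefore needed after the key step.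

Design remark: the carbamate nitrogen is masked in the flask for each of the two ortho-lithiations. In step 5 a trimethylsilyl group is used, because that sequence stays cold until the quench. In step 6 the somewhat sturdier triethylsilyl group is used, because the N-silyl carbamate is carried through zincation and a coupling at 65 °C, where loss of silicon from nitrogen would expose an N-metal carbamate prone to eliminate isopropyl isocyanate. Both N–Si bonds should hydrolyse in a buffered NH4Cl work-up, so the acid-labile aryl–silicon bond of the electron-rich ring meets only basic or neutral conditions from step 5 to aryne formation in step 9.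

**Step 1**
Reactants: 1 2',4',6'-trihydroxyacetophenone
Product: 2 1-[2,4-bis(benzyloxy)-6-hydroxyphenyl]ethanone
Conditions: BnBr (2.1 equiv), K2CO3, DMF, rt
Reagents that add atoms: benzyl bromide BrCc1ccccc1
Why: Williamson etherification that stops at the diether because the hydroxyl hydrogen-bonded to the acetyl carbonyl is far less nucleophilic, which differentiates the three oxygens of the future flavanone ring A at the outset.

**Step 2**
Reactants: 2 1-[2,4-bis(benzyloxy)-6-hydroxyphenyl]ethanone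
Product: 3 1-[4,6-bis(benzyloxy)-2-hydroxy-3-iodophenyl]ethanone
Conditions: BnMe3N+ ICl2−, NaHCO3, CH2Cl2/MeOH, rt
Reagents that add atoms: benzyltrimethylammonium dichloroiodate C[N+](C)(C)Cc1ccccc1.Cl[I-]Cl
Why: Electrophilic aromatic iodination with a mild source of electrophilic iodine, which for chelated 2-hydroxy-4,6-dialkoxyacetophenones is directed to the carbon ortho to the free hydroxyl, the future C8.

**Step 3**
Reactants: 3 1-[4,6-bis(benzyloxy)-2-hydroxy-3-iodophenyl]ethanone
Product: 4 1-[4,6-bis(benzyloxy)-3-iodo-2-(methoxymethoxy)phenyl]ethanone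
Conditions: NaH, MOMCl, DMF, 0 °C to rt
Reagents that add atoms: chloromethyl methyl ether COCCl
Why: Williamson-type O-alkylation of the sodium phenoxide masks the one oxygen that becomes O1 as an acetal that tolerates organozinc, amine base and fluoride and is later removed by dilute acid without loss of benzyl ethers.

**Step 4**
Reactants: 5 3,5-bis(benzyloxy)phenol
Product: 6 3,5-bis(benzyloxy)phenyl N-(propan-2-yl)carbamate
Conditions: i-PrNCO, Et3N (cat.), CH2Cl2, rt
Reagents that add atoms: isopropyl isocyanate CC(C)N=C=O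
Why: Base-catalysed addition of the phenol to the isocyanate gives an N-monoalkyl carbamate that serves as ortho-metalation director and as a phenol mask removable later by mild elimination.

**Step 5**
Reactants: 6 3,5-bis(benzyloxy)phenyl N-(propan-2-yl)carbamate
Product: 10 3,5-bis(benzyloxy)-2-(trimethylsilyl)phenyl N-(propan-2-yl)carbamate, via N-trimethylsilyl carbamate 7 (not isolated), via aryllithium 8 (not isolated), via N-trimethylsilyl arylsilane 9 (not isolated)
Conditions: TMSOTf, TMEDA, Et2O, 0 °C to rt; n-BuLi, TMEDA, −78 °C; TMSCl, −78 °C to rt; aq. NH4Cl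
Reagents that add atoms: chlorotrimethylsilane C[Si](C)(C)Cl
Why: Directed ortho-metalation, in which the carbamate (N-silylated in the flask so that its N–H cannot be deprotonated and trigger loss of isocyanate) and the neighbouring benzyloxy group jointly direct lithiation to the carbon between them, the aryllithium is trapped by TMSCl, and the labile N–SiMe3 bond is hydrolysed on work-up.

**Step 6**
Reactants: 10 3,5-bis(benzyloxy)-2-(trimethylsilyl)phenyl N-(propan-2-yl)carbamate; 4 1-[4,6-bis(benzyloxy)-3-iodo-2-(methoxymethoxy)phenyl]ethanone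
Product: 15 2-[3-acetyl-4,6-bis(benzyloxy)-2-(methoxymethoxy)phenyl]-3,5-bis(benzyloxy)-6-(trimethylsilyl)phenyl N-(propan-2-yl)carbamate, via N-triethylsilyl carbamate 11 (not isolated), via aryllithium 12 (not isolated), via arylzinc chloride 13 (not isolated), via N-triethylsilyl biaryl 14 (not isolated)
Conditions: TESOTf, TMEDA, Et2O, 0 °C to rt; n-BuLi, TMEDA, −78 °C; ZnCl2 (THF), −78 °C to rt; 4, Pd2(dba)3, RuPhos, THF, 65 °C; aq. NH4Cl/MeOH
Reagents that add atoms: none
Why: A second in-flask N-silylation and carbamate-directed ortho-lithiation at the one remaining carbon between carbamate and benzyloxy, transmetalation to zinc and Negishi coupling under a bulky dialkylbiarylphosphine ligand suited to tetra-ortho-substituted biaryls should forge the C8–C8'' bond, the arylzinc species being unreactive toward the methyl ketone of 4 and the N–SiEt3 bond being hydrolysed in the buffered work-up.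

**Step 7**
Reactants: 15 2-[3-acetyl-4,6-bis(benzyloxy)-2-(methoxymethoxy)phenyl]-3,5-bis(benzyloxy)-6-(trimethylsilyl)phenyl N-(propan-2-yl)carbamate
Product: 17 2-[3-acetyl-4,6-bis(benzyloxy)-2-(methoxymethoxy)phenyl]-3,5-bis(benzyloxy)-6-(trimethylsilyl)phenyl trifluoromethanesulfonate, via silyl phenol 16 (not isolated)
Conditions: Et2NH, DBU, MeCN, 40 °C; then PhNTf2, rt
Reagents that add atoms: N-phenylbis(trifluoromethanesulfonimide) O=S(=O)(N(c1ccccc1)S(=O)(=O)C(F)(F)F)C(F)(F)F
Why: E1cB cleavage of the N–H carbamate (the expelled isocyanate is scavenged by Et2NH) should free the hindered phenoxide without exposing the aryl–silicon bond to acid, and O-sulfonylation in the same flask gives the ortho-silylaryl triflate.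

**Step 8**
Reactants: 18 1-(benzyloxy)-4-ethynylbenzene
Product: 21 3-[4-(benzyloxy)phenyl]prop-2-ynoic acid, via lithium acetylide 19 (not isolated), via lithium carboxylate 20 (not isolated)
Conditions: n-BuLi, THF, −78 °C; CO2; 1 M HCl
Reagents that add atoms: carbon dioxide O=C=O
Why: Deprotonation of the terminal alkyne and carboxylation of the lithium acetylide is the standard entry to arylpropiolic acids, and the benzyl ether is inert to it.

**Step 9**
Reactants: 17 2-[3-acetyl-4,6-bis(benzyloxy)-2-(methoxymethoxy)phenyl]-3,5-bis(benzyloxy)-6-(trimethylsilyl)phenyl trifluoromethanesulfonate; 21 3-[4-(benzyloxy)phenyl]prop-2-ynoic acid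
Product: 24 8-[3-acetyl-4,6-bis(benzyloxy)-2-(methoxymethoxy)phenyl]-5,7-bis(benzyloxy)-2-[4-(benzyloxy)phenyl]-4H-chromen-4-one, via aryne 22 (not isolated), via hydroxyaryl ynone 23 (not isolated)
Conditions: 21 (2.5 equiv), CsF (6 equiv), THF, 90 °C (sealed tube); then Et2NH, 50 °C
Reagents that add atoms: none
Why: Proposed new method: fluoride removes the silyl group of 17 and triflate leaves to give aryne 22 (C4a''≡C8a''), the propiolate oxygen adds at C8a'', the aryl anion left at C4a'' takes the acyl group through a four-membered transition state to give the phenoxide of ynone 23, and Et2NH, added once the aryne is consumed, converts the ynone through its enaminone into the 4-pyranone. The closest known reactions are the fluoride-induced insertion of arynes into the C–O bond of carboxylic acids to give ortho-hydroxyaryl ketones and the amine-mediated cyclisation of ortho-hydroxyaryl ynones to flavones; new is their union on a tetrasubstituted aryne that bears an ortho aryl group. The one ring formed, the pyranone of the flavone, closes in the 6-endo-dig mode, which the secondary amine enforces over 5-exo-dig closure to an aurone. No stereocentre is created. The step needs carboxylate attack at C8a'' and not at C4a'': the 5''-benzyloxy group polarises the aryne so that the carbon remote from it is the electrophilic terminus and the developing negative charge sits beside the inductively withdrawing oxygen, and this has to outweigh the shielding of C8a'' by the neighbouring aryl ring. The carboxylate is used in excess and at high concentration so that intermolecular capture outruns attack of the ortho ether oxygens of the neighbouring ring on the aryne, and the surplus CsF holds the acid as its cesium salt so that little free acid is left to protonate the aryl anion before acyl transfer.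

**Step 10**
Reactants: 24 8-[3-acetyl-4,6-bis(benzyloxy)-2-(methoxymethoxy)phenyl]-5,7-bis(benzyloxy)-2-[4-(benzyloxy)phenyl]-4H-chromen-4-one
Product: 27 5,7-bis(benzyloxy)-8-{5,7-bis(benzyloxy)-2-[4-(benzyloxy)phenyl]-4-oxo-4H-chromen-8-yl}-4H-chromen-4-one, via enaminone 25 (not isolated), via hydroxy enaminone 26 (not isolated)
Conditions: Me2NCH(OMe)2, toluene, 110 °C; then HCl, MeOH/THF, 50 °C
Reagents that add atoms: N,N-dimethylformamide dimethyl acetal COC(OC)N(C)C
Why: Enaminone condensation of the methyl ketone followed by acid, which removes the MOM acetal and lets the freed phenol displace dimethylamine by addition–elimination, is the standard chromone synthesis from ortho-oxygenated acetophenones, and the flavone unit has no acidic methyl group to compete.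

**Step 11**
Reactants: 27 5,7-bis(benzyloxy)-8-{5,7-bis(benzyloxy)-2-[4-(benzyloxy)phenyl]-4-oxo-4H-chromen-8-yl}-4H-chromen-4-one; 28 4-(benzyloxy)phenylboronic acid
Product: 29 (2S)-5,7-bis(benzyloxy)-8-{5,7-bis(benzyloxy)-2-[4-(benzyloxy)phenyl]-4-oxo-4H-chromen-8-yl}-2-[4-(benzyloxy)phenyl]-2,3-dihydro-4H-chromen-4-one
Conditions: preformed [Rh(OH)((S)-MeO-F12-BIPHEP)]2 (cat.), toluene/H2O, 50 °C
Reagents that add atoms: none
Why: Rhodium-catalysed asymmetric 1,4-addition of an arylboronic acid (Hayashi–Miyaura type) to the 2-unsubstituted chromone, a known entry to 5,7-dioxygenated flavanones, in which the aryl–rhodium species held by the chiral bisphosphine adds to the Re face of C2 and so sets C2 as S under catalyst control whatever the sense of the biaryl axis, while the 2-aryl-substituted flavone enone is too hindered to react and the base-free medium avoids ring opening of the product.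

**Step 12**
Reactants: 29 (2S)-5,7-bis(benzyloxy)-8-{5,7-bis(benzyloxy)-2-[4-(benzyloxy)phenyl]-4-oxo-4H-chromen-8-yl}-2-[4-(benzyloxy)phenyl]-2,3-dihydro-4H-chromen-4-one
Product: 30 (2S)-5,7-dihydroxy-8-[5,7-dihydroxy-2-(4-hydroxyphenyl)-4-oxo-4H-chromen-8-yl]-2-(4-hydroxyphenyl)-2,3-dihydro-4H-chromen-4-one
Conditions: H2 (1 atm), Pd/C, THF/MeOH, rt
Reagents that add atoms: none
Why: Hydrogenolysis of the six benzyl aryl ethers over palladium on carbon should free all phenols in one neutral operation that leaves the base-sensitive C2 stereocentre and the flavone enone untouched.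

**Compound list**

1 | 2',4',6'-trihydroxyacetophenone | CC(=O)c1c(O)cc(O)cc1O | starting material
2 | 1-[2,4-bis(benzyloxy)-6-hydroxyphenyl]ethanone | CC(=O)c1c(O)cc(OCc2ccccc2)cc1OCc1ccccc1 | intermediate
3 | 1-[4,6-bis(benzyloxy)-2-hydroxy-3-iodophenyl]ethanone | CC(=O)c1c(O)c(I)c(OCc2ccccc2)cc1OCc1ccccc1 | intermediate
4 | 1-[4,6-bis(benzyloxy)-3-iodo-2-(methoxymethoxy)phenyl]ethanone | CC(=O)c1c(OCOC)c(I)c(OCc2ccccc2)cc1OCc1ccccc1 | intermediate
5 | 3,5-bis(benzyloxy)phenol | Oc1cc(OCc2ccccc2)cc(OCc2ccccc2)c1 | starting material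
6 | 3,5-bis(benzyloxy)phenyl N-(propan-2-yl)carbamate | CC(C)NC(=O)Oc1cc(OCc2ccccc2)cc(OCc2ccccc2)c1 | intermediate
7 | 3,5-bis(benzyloxy)phenyl N-(propan-2-yl)-N-(trimethylsilyl)carbamate (formed in the flask) | CC(C)N(C(=O)Oc1cc(OCc2ccccc2)cc(OCc2ccccc2)c1)[Si](C)(C)C | intermediate
8 | 2-lithio derivative of 7 (formed in the flask) | CC(C)N(C(=O)Oc1c([Li])c(OCc2ccccc2)cc(OCc2ccccc2)c1)[Si](C)(C)C | intermediate
9 | 3,5-bis(benzyloxy)-2-(trimethylsilyl)phenyl N-(propan-2-yl)-N-(trimethylsilyl)carbamate (formed in the flask) | CC(C)N(C(=O)Oc1c([Si](C)(C)C)c(OCc2ccccc2)cc(OCc2ccccc2)c1)[Si](C)(C)C | intermediate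
10 | 3,5-bis(benzyloxy)-2-(trimethylsilyl)phenyl N-(propan-2-yl)carbamate | CC(C)NC(=O)Oc1c([Si](C)(C)C)c(OCc2ccccc2)cc(OCc2ccccc2)c1 | intermediate
11 | 3,5-bis(benzyloxy)-2-(trimethylsilyl)phenyl N-(propan-2-yl)-N-(triethylsilyl)carbamate (formed in the flask) | CC(C)N(C(=O)Oc1c([Si](C)(C)C)c(OCc2ccccc2)cc(OCc2ccccc2)c1)[Si](CC)(CC)CC | intermediate
12 | 6-lithio derivative of 11 (formed in the flask) | CC(C)N(C(=O)Oc1c([Si](C)(C)C)c(OCc2ccccc2)cc(OCc2ccccc2)c1[Li])[Si](CC)(CC)CC | intermediate
13 | 6-(chlorozincio) derivative of 11 (formed in the flask) | CC(C)N(C(=O)Oc1c([Si](C)(C)C)c(OCc2ccccc2)cc(OCc2ccccc2)c1[Zn]Cl)[Si](CC)(CC)CC | intermediate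
14 | N-(triethylsilyl) derivative of 15 (formed in the flask) | CC(C)N(C(=O)Oc1c([Si](C)(C)C)c(OCc2ccccc2)cc(OCc2ccccc2)c1-c1c(OCOC)c(C(C)=O)c(OCc2ccccc2)cc1OCc1ccccc1)[Si](CC)(CC)CC | intermediate
15 | 2-[3-acetyl-4,6-bis(benzyloxy)-2-(methoxymethoxy)phenyl]-3,5-bis(benzyloxy)-6-(trimethylsilyl)phenyl N-(propan-2-yl)carbamate | CC(C)NC(=O)Oc1c([Si](C)(C)C)c(OCc2ccccc2)cc(OCc2ccccc2)c1-c1c(OCOC)c(C(C)=O)c(OCc2ccccc2)cc1OCc1ccccc1 | intermediate
16 | 1-[4,6-bis(benzyloxy)-3-[4,6-bis(benzyloxy)-2-hydroxy-3-(trimethylsilyl)phenyl]-2-(methoxymethoxy)phenyl]ethanone (formed in the flask) | Oc1c([Si](C)(C)C)c(OCc2ccccc2)cc(OCc2ccccc2)c1-c1c(OCOC)c(C(C)=O)c(OCc2ccccc2)cc1OCc1ccccc1 | intermediate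
17 | 2-[3-acetyl-4,6-bis(benzyloxy)-2-(methoxymethoxy)phenyl]-3,5-bis(benzyloxy)-6-(trimethylsilyl)phenyl trifluoromethanesulfonate | O=S(=O)(Oc1c([Si](C)(C)C)c(OCc2ccccc2)cc(OCc2ccccc2)c1-c1c(OCOC)c(C(C)=O)c(OCc2ccccc2)cc1OCc1ccccc1)C(F)(F)F | intermediate
18 | 1-(benzyloxy)-4-ethynylbenzene | C#Cc1ccc(OCc2ccccc2)cc1 | starting material
19 | lithium [4-(benzyloxy)phenyl]acetylide (formed in the flask) | [Li]C#Cc1ccc(OCc2ccccc2)cc1 | intermediate
20 | lithium 3-[4-(benzyloxy)phenyl]prop-2-ynoate (formed in the flask) | [Li+].[O-]C(=O)C#Cc1ccc(OCc2ccccc2)cc1 | intermediate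
21 | 3-[4-(benzyloxy)phenyl]prop-2-ynoic acid | OC(=O)C#Cc1ccc(OCc2ccccc2)cc1 | intermediate
22 | 3-[3-acetyl-4,6-bis(benzyloxy)-2-(methoxymethoxy)phenyl]-4,6-bis(benzyloxy)-1,2-didehydrobenzene (aryne, formed in the flask) | C1#CC(OCc2ccccc2)=CC(OCc2ccccc2)=C1-c1c(OCOC)c(C(C)=O)c(OCc2ccccc2)cc1OCc1ccccc1 | intermediate
23 | 1-{3-[3-acetyl-4,6-bis(benzyloxy)-2-(methoxymethoxy)phenyl]-4,6-bis(benzyloxy)-2-hydroxyphenyl}-3-[4-(benzyloxy)phenyl]prop-2-yn-1-one (formed in the flask) | O=C(C#Cc1ccc(OCc2ccccc2)cc1)c1c(O)c(-c2c(OCOC)c(C(C)=O)c(OCc3ccccc3)cc2OCc2ccccc2)c(OCc2ccccc2)cc1OCc1ccccc1 | intermediate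
24 | 8-[3-acetyl-4,6-bis(benzyloxy)-2-(methoxymethoxy)phenyl]-5,7-bis(benzyloxy)-2-[4-(benzyloxy)phenyl]-4H-chromen-4-one | O=c1cc(-c2ccc(OCc3ccccc3)cc2)oc2c(-c3c(OCOC)c(C(C)=O)c(OCc4ccccc4)cc3OCc3ccccc3)c(OCc3ccccc3)cc(OCc3ccccc3)c12 | intermediate
25 | 8-{4,6-bis(benzyloxy)-3-[(2E)-3-(dimethylamino)prop-2-enoyl]-2-(methoxymethoxy)phenyl}-5,7-bis(benzyloxy)-2-[4-(benzyloxy)phenyl]-4H-chromen-4-one (formed in the flask) | O=c1cc(-c2ccc(OCc3ccccc3)cc2)oc2c(-c3c(OCOC)c(C(=O)/C=C/N(C)C)c(OCc4ccccc4)cc3OCc3ccccc3)c(OCc3ccccc3)cc(OCc3ccccc3)c12 | intermediate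
26 | 8-{4,6-bis(benzyloxy)-3-[(2E)-3-(dimethylamino)prop-2-enoyl]-2-hydroxyphenyl}-5,7-bis(benzyloxy)-2-[4-(benzyloxy)phenyl]-4H-chromen-4-one (formed in the flask) | O=c1cc(-c2ccc(OCc3ccccc3)cc2)oc2c(-c3c(O)c(C(=O)/C=C/N(C)C)c(OCc4ccccc4)cc3OCc3ccccc3)c(OCc3ccccc3)cc(OCc3ccccc3)c12 | intermediate
27 | 5,7-bis(benzyloxy)-8-{5,7-bis(benzyloxy)-2-[4-(benzyloxy)phenyl]-4-oxo-4H-chromen-8-yl}-4H-chromen-4-one | O=c1ccoc2c(-c3c(OCc4ccccc4)cc(OCc4ccccc4)c4c(=O)cc(-c5ccc(OCc6ccccc6)cc5)oc34)c(OCc3ccccc3)cc(OCc3ccccc3)c12 | intermediate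
28 | 4-(benzyloxy)phenylboronic acid | OB(O)c1ccc(OCc2ccccc2)cc1 | starting material
29 | (2S)-5,7-bis(benzyloxy)-8-{5,7-bis(benzyloxy)-2-[4-(benzyloxy)phenyl]-4-oxo-4H-chromen-8-yl}-2-[4-(benzyloxy)phenyl]-2,3-dihydro-4H-chromen-4-one | O=C1C[C@@H](c2ccc(OCc3ccccc3)cc2)Oc2c(-c3c(OCc4ccccc4)cc(OCc4ccccc4)c4c(=O)cc(-c5ccc(OCc6ccccc6)cc5)oc34)c(OCc3ccccc3)cc(OCc3ccccc3)c12 | intermediate
30 | (2S)-5,7-dihydroxy-8-[5,7-dihydroxy-2-(4-hydroxyphenyl)-4-oxo-4H-chromen-8-yl]-2-(4-hydroxyphenyl)-2,3-dihydro-4H-chromen-4-one (CNP0339995.1, the 8,8''-linked naringenin–apigenin dimer) | O=C1C[C@@H](c2ccc(O)cc2)Oc2c1c(O)cc(O)c2-c1c(O)cc(O)c2c(=O)cc(-c3ccc(O)cc3)oc12 | target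

**Step count.** Total: 12 steps. Longest linear sequence: 9 steps (steps 1, 2, 3, 6, 7, 9, 10, 11, 12).

**Steps most likely to fail**

Step 9 (proposed new method). Several processes could divert the aryne or its partner: the carboxylate may add at C4a'' because the neighbouring aryl ring shields C8a''; the aryl anion may be protonated before acyl transfer, leaving only an O-aryl ester; an ortho ether oxygen of the neighbouring ring may capture the aryne intramolecularly; the propiolate may lose carbon dioxide at the reaction temperature; and the ynone may close 5-exo to an aurone. The fallback uses known chemistry and the silicon atom as a positional marker. It sets out from carbamate 15. ICl (1 equiv, CH2Cl2, −78 °C) should effect ipso-iododesilylation, attack at the silicon-bearing carbon being faster than at the free ring positions, to give 2-[3-acetyl-4,6-bis(benzyloxy)-2-(methoxymethoxy)phenyl]-3,5-bis(benzyloxy)-6-iodophenyl N-(propan-2-yl)carbamate F1. Et2NH/DBU in MeCN should then cleave the carbamate to 1-[4,6-bis(benzyloxy)-3-[4,6-bis(benzyloxy)-2-hydroxy-3-iodophenyl]-2-(methoxymethoxy)phenyl]ethanone F2. Carbonylative Sonogashira coupling of this ortho-iodophenol with alkyne 18 (PdCl2(PPh3)2, CO at 1 atm, Et2NH, 60 °C) passes through ynone 23, which the amine closes 6-endo, and the sequence comes back to the route at flavone 24.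

Step 6. Transmetalation and reductive elimination at the tetra-ortho-substituted junction may be too slow, so that protodezincation of 13 and reduction of iodide 4 take over. The fallback sets out from carbamate 10 and changes the coupling manifold. The same N-silylation and lithiation (through 11 and 12) is followed by a quench with 2-isopropoxy-4,4,5,5-tetramethyl-1,3,2-dioxaborolane, which should give the N-silyl boronate 3,5-bis(benzyloxy)-2-(4,4,5,5-tetramethyl-1,3,2-dioxaborolan-2-yl)-6-(trimethylsilyl)phenyl N-(propan-2-yl)-N-(triethylsilyl)carbamate F3. The buffered aqueous work-up hydrolyses its N–Si bond to the isolable boronic ester 3,5-bis(benzyloxy)-2-(4,4,5,5-tetramethyl-1,3,2-dioxaborolan-2-yl)-6-(trimethylsilyl)phenyl N-(propan-2-yl)carbamate F4. The purified ester is then joined to iodide 4 by Suzuki–Miyaura coupling (Pd(OAc)2, SPhos, K3PO4, toluene/H2O, 90 °C), coming back to the route at biaryl 15. Should the base cleave the carbamate during the coupling, the product would be phenol 16, which step 7 needs anyway.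

Step 11. Aryl transfer to the hindered, electron-rich chromone may be slow or poorly face-selective, and the flavanone may ring-open to the chalcone. The fallback sets out from flavone 24. Claisen–Schmidt condensation with 4-(benzyloxy)benzaldehyde (KOH, EtOH/THF, rt) should give the chalcone 8-{4,6-bis(benzyloxy)-3-[(2E)-3-[4-(benzyloxy)phenyl]prop-2-enoyl]-2-(methoxymethoxy)phenyl}-5,7-bis(benzyloxy)-2-[4-(benzyloxy)phenyl]-4H-chromen-4-one F5. HCl in MeOH/THF removes the MOM group to give the 2'-hydroxychalcone 8-{4,6-bis(benzyloxy)-3-[(2E)-3-[4-(benzyloxy)phenyl]prop-2-enoyl]-2-hydroxyphenyl}-5,7-bis(benzyloxy)-2-[4-(benzyloxy)phenyl]-4H-chromen-4-one F6. NaOAc in refluxing EtOH closes it by oxa-Michael addition to the racemic flavanone rac-5,7-bis(benzyloxy)-8-{5,7-bis(benzyloxy)-2-[4-(benzyloxy)phenyl]-4-oxo-4H-chromen-8-yl}-2-[4-(benzyloxy)phenyl]-2,3-dihydro-4H-chromen-4-one F7. Preparative HPLC on a chiral stationary phase resolves it, and the 2S enantiomer rejoins the route at 29.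

**Further compounds**

F1 | step 9 | 2-[3-acetyl-4,6-bis(benzyloxy)-2-(methoxymethoxy)phenyl]-3,5-bis(benzyloxy)-6-iodophenyl N-(propan-2-yl)carbamate | CC(C)NC(=O)Oc1c(I)c(OCc2ccccc2)cc(OCc2ccccc2)c1-c1c(OCOC)c(C(C)=O)c(OCc2ccccc2)cc1OCc1ccccc1
F2 | step 9 | 1-[4,6-bis(benzyloxy)-3-[4,6-bis(benzyloxy)-2-hydroxy-3-iodophenyl]-2-(methoxymethoxy)phenyl]ethanone | Oc1c(I)c(OCc2ccccc2)cc(OCc2ccccc2)c1-c1c(OCOC)c(C(C)=O)c(OCc2ccccc2)cc1OCc1ccccc1
F3 | step 6 | 3,5-bis(benzyloxy)-2-(4,4,5,5-tetramethyl-1,3,2-dioxaborolan-2-yl)-6-(trimethylsilyl)phenyl N-(propan-2-yl)-N-(triethylsilyl)carbamate | CC(C)N(C(=O)Oc1c([Si](C)(C)C)c(OCc2ccccc2)cc(OCc2ccccc2)c1B1OC(C)(C)C(C)(C)O1)[Si](CC)(CC)CC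
F4 | step 6 | 3,5-bis(benzyloxy)-2-(4,4,5,5-tetramethyl-1,3,2-dioxaborolan-2-yl)-6-(trimethylsilyl)phenyl N-(propan-2-yl)carbamate | CC(C)NC(=O)Oc1c([Si](C)(C)C)c(OCc2ccccc2)cc(OCc2ccccc2)c1B1OC(C)(C)C(C)(C)O1
F5 | step 11 | 8-{4,6-bis(benzyloxy)-3-[(2E)-3-[4-(benzyloxy)phenyl]prop-2-enoyl]-2-(methoxymethoxy)phenyl}-5,7-bis(benzyloxy)-2-[4-(benzyloxy)phenyl]-4H-chromen-4-one | O=c1cc(-c2ccc(OCc3ccccc3)cc2)oc2c(-c3c(OCOC)c(C(=O)/C=C/c4ccc(OCc5ccccc5)cc4)c(OCc4ccccc4)cc3OCc3ccccc3)c(OCc3ccccc3)cc(OCc3ccccc3)c12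
F6 | step 11 | 8-{4,6-bis(benzyloxy)-3-[(2E)-3-[4-(benzyloxy)phenyl]prop-2-enoyl]-2-hydroxyphenyl}-5,7-bis(benzyloxy)-2-[4-(benzyloxy)phenyl]-4H-chromen-4-one | O=c1cc(-c2ccc(OCc3ccccc3)cc2)oc2c(-c3c(O)c(C(=O)/C=C/c4ccc(OCc5ccccc5)cc4)c(OCc4ccccc4)cc3OCc3ccccc3)c(OCc3ccccc3)cc(OCc3ccccc3)c12
F7 | step 11 | rac-5,7-bis(benzyloxy)-8-{5,7-bis(benzyloxy)-2-[4-(benzyloxy)phenyl]-4-oxo-4H-chromen-8-yl}-2-[4-(benzyloxy)phenyl]-2,3-dihydro-4H-chromen-4-one | O=C1CC(c2ccc(OCc3ccccc3)cc2)Oc2c(-c3c(OCc4ccccc4)cc(OCc4ccccc4)c4c(=O)cc(-c5ccc(OCc6ccccc6)cc5)oc34)c(OCc3ccccc3)cc(OCc3ccccc3)c12
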